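**Strategy.** The ten-membered carbocycle is closed last, at the C2–C3 bond (germacrane numbering: lactone O–C6, C7, C11, C12; alkenes C1=C10 and C4=C5). The step exploits the (Z)-homoallylic 1,5-dioxygen array C3(O)–C2–C1=C10(CH3)–C9(O). In the open precursor a γ-lactone carries a (Z)-enal arm (C3) on C6 and a 4-hydroxy-3-methylalk-2-enylstannane arm (C9–OH, C2–SnBu3) on C7. SnCl4 moves tin to C10 on the hydroxyl face; the allyltin trichloride then adds to the aldehyde through a chair, forming C2–C3, the Z C1=C10 alkene and the C3 carbinol in one operation. The lactone stereotriad comes from anti conjugate addition and kinetic protonation on a butenolide.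

Key step: step 14

Remark: germacrane numbering is used for the target carbons throughout; N-methoxy-N-methylbut-2-ynamide (5) and (1,3-dioxolan-2-ylmethyl)magnesium bromide (12) are taken as commercial.

Step 1
Reactants: 1 prop-2-yn-1-ol
Product: 3 (Z)-3-iodo-2-methylprop-2-en-1-ol, via alkenylmagnesium bromide 2 (not isolated)
Conditions: MeMgBr (2.2 equiv), CuI (10 mol %), THF, −10 °C → rt; then I2, −10 °C
Reagents that add atoms: methylmagnesium bromide, C[Mg]Br; iodine, II
Why: Copper-catalysed anti carbomagnesiation of the propargyl alkoxide puts CH3 on the inner and magnesium on the terminal alkyne carbon, and iodinolysis with retention should give the Z iodoalkene (future C3–C4(CH3)=C5).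

Step 2
Reactants: 3 (Z)-3-iodo-2-methylprop-2-en-1-ol
Product: 4 tert-butyl{[(Z)-3-iodo-2-methylprop-2-en-1-yl]oxy}dimethylsilane
Conditions: TBSCl, imidazole, CH2Cl2, 0 °C → rt
Reagents that add atoms: tert-butyldimethylsilyl chloride, CC(C)(C)[Si](C)(C)Cl
Why: Standard silylation of the primary alcohol masks the future C3 hydroxyl against the organometallic steps that follow.

Step 3
Reactants: 4 silyl ether; 5 N-methoxy-N-methylbut-2-ynamide
Product: 7 (Z)-7-[(tert-butyldimethylsilyl)oxy]-6-methylhept-5-en-2-yn-4-one, via alkenyllithium 6 (not isolated)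
Conditions: t-BuLi (2.1 equiv), Et2O, −78 °C; then 5, −78 → −30 °C
Reagents that add atoms: none
Why: Iodine–lithium exchange retains the alkene geometry at −78 °C and the Weinreb amide accepts one addition through its chelated tetrahedral intermediate, so the ynone should result (Weinreb ketone synthesis).

Step 4
Reactants: 7 ynone
Product: 8 (R,Z)-7-[(tert-butyldimethylsilyl)oxy]-6-methylhept-5-en-2-yn-4-ol
Conditions: (R)-Alpine-Borane [B-isopinocampheyl-9-borabicyclo[3.3.1]nonane from (+)-α-pinene, 2 equiv], neat, rt; then ethanolamine, Et2O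
Reagents that add atoms: none
Why: The Midland Alpine-Borane reduction transfers the pinanyl hydride through a cyclic transition state in which the slim propynyl group is the small substituent, which should set the R carbinol centre that becomes C6.

Step 5
Reactants: 8 propargylic alcohol
Product: 10 (2Z,4R,5Z)-7-[(tert-butyldimethylsilyl)oxy]-2-iodo-6-methylhepta-2,5-dien-4-ol, via cyclic alkenylalanate 9 (not isolated)
Conditions: NaAlH2(OCH2CH2OMe)2 (1.6 equiv), THF, 0 °C → rt; EtOAc; then I2, −78 → 0 °C
Reagents that add atoms: iodine, II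
Why: Alkoxide-directed trans hydroalumination places aluminium on the distal alkyne carbon in a five-membered alanate, so iodinolysis with retention should give the iodoalkene with iodine cis to the carbinol carbon.

Step 6
Reactants: 10 iodo dienol
Product: 11 (R)-5-[(Z)-3-[(tert-butyldimethylsilyl)oxy]-2-methylprop-1-en-1-yl]-3-methylfuran-2(5H)-one
Conditions: PdCl2(PPh3)2 (5 mol %), CO (1 atm), 2,6-lutidine, THF, 45 °C
Reagents that add atoms: carbon monoxide, [C-]#[O+]
Why: Oxidative addition to the alkenyl iodide, CO insertion and capture of the acylpalladium by the cis hydroxyl (carbonylative lactonisation) should give the α-methylbutenolide without touching C6.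

Step 7
Reactants: 11 butenolide; 12 (1,3-dioxolan-2-ylmethyl)magnesium bromide
Product: 14 (3R,4S,5S)-4-(1,3-dioxolan-2-ylmethyl)-5-[(Z)-3-[(tert-butyldimethylsilyl)oxy]-2-methylprop-1-en-1-yl]-3-methyldihydrofuran-2(3H)-one, via silyl ketene acetal 13 (not isolated)
Conditions: 12 (1.5 equiv), CuBr·SMe2 (20 mol %), Me3SiCl (2 equiv), THF, −78 °C; then saturated aqueous NH4Cl, −78 → 0 °C
Reagents that add atoms: none
Why: Copper-catalysed 1,4-addition should deliver the acetal carbon to C7 anti to the C6 alkenyl group, and kinetic protonation of the ketene acetal at C11 anti to the new C7 substituent should leave the methyl cis to it, setting C7 (S) and C11 (R).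

Step 8
Reactants: 14 acetal lactone
Product: 15 2-[(2S,3S,4R)-2-[(Z)-3-hydroxy-2-methylprop-1-en-1-yl]-4-methyl-5-oxooxolan-3-yl]acetaldehyde
Conditions: 1 M HCl, THF, rt
Reagents that add atoms: water, O
Why: Aqueous acid should hydrolyse the dioxolane and the primary silyl ether in one operation, and no stereocentre is at risk because C7 is β to the new aldehyde and the lactone α-carbon does not enolise in dilute acid.

Step 9
Reactants: 16 but-2-yn-1-ol
Product: 18 (Z)-3-iodobut-2-en-1-ol, via cyclic alkenylalanate 17 (not isolated)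
Conditions: NaAlH2(OCH2CH2OMe)2 (1.6 equiv), THF, 0 °C → rt; EtOAc; then I2, −78 → 0 °C
Reagents that add atoms: iodine, II
Why: The same hydroxyl-directed trans hydroalumination–iodination as in step 5 should put iodine on the methyl-bearing carbon cis to CH2OH (future C10, C1, C2).

Step 10
Reactants: 18 (Z)-3-iodobut-2-en-1-ol
Product: 19 (Z)-1-chloro-3-iodobut-2-ene
Conditions: N-chlorosuccinimide, Me2S, CH2Cl2, −20 → 0 °C
Reagents that add atoms: N-chlorosuccinimide, ClN1C(=O)CCC1=O
Why: Corey–Kim chlorination converts the primary allylic alcohol to the chloride by SN2 displacement of the alkoxysulfonium ion, without allylic transposition or loss of alkene geometry.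

Step 11
Reactants: 19 (Z)-1-chloro-3-iodobut-2-ene
Product: 20 (Z)-tributyl(3-iodobut-2-en-1-yl)stannane
Conditions: Bu3SnH, LiN(iPr)2, THF, 0 °C; then 19, −78 °C
Reagents that add atoms: tributyltin hydride, CCCC[SnH](CCCC)CCCC
Why: Tributylstannyllithium should displace the primary allylic chloride by SN2 at −78 °C faster than it attacks the alkenyl iodide, giving the allylstannane with the Z geometry intact.

Step 12
Reactants: 15 hydroxy aldehyde; 20 iodo stannane
Product: 21 (3R,4S,5S)-4-[(2R,3Z)-2-hydroxy-3-methyl-5-(tributylstannyl)pent-3-en-1-yl]-5-[(Z)-3-hydroxy-2-methylprop-1-en-1-yl]-3-methyldihydrofuran-2(3H)-one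
Conditions: CrCl2 (4 equiv), NiCl2 (2 mol %), chiral oxazoline–sulfonamide ligand N-[2-(4-isopropyl-4,5-dihydro-1,3-oxazol-2-yl)-6-methylphenyl]methanesulfonamide (the enantiomer that directs Si-face addition, 4.4 equiv), Et3N, THF, rt
Reagents that add atoms: none
Why: In the Nozaki–Hiyama–Kishi coupling zerovalent nickel inserts into the C–I bond and the alkenyl group passes to trivalent chromium and adds to the aldehyde with retention of alkene geometry and tolerance of hydroxyl, lactone and allylstannane, while the chiral sulfonamide on chromium should direct Si-face attack to give the 9R carbinol.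

Step 13
Reactants: 21 diol stannane
Product: 22 (Z)-3-[(2S,3S,4R)-3-[(2R,3Z)-2-hydroxy-3-methyl-5-(tributylstannyl)pent-3-en-1-yl]-4-methyl-5-oxooxolan-2-yl]-2-methylprop-2-enal
Conditions: [Cu(MeCN)4]OTf (5 mol %), 2,2′-bipyridine (5 mol %), TEMPO (5 mol %), N-methylimidazole (10 mol %), air, MeCN, rt
Reagents that add atoms: none
Why: The copper/TEMPO aerobic oxidation is selective for the primary allylic alcohol over the hindered secondary C9 alcohol and is neutral enough to keep the Z enal and the allylstannane intact.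

Step 14
Reactants: 22 stannyl enal
Product: 24 (3S,6S,7S,9R,11R)-3,9-dihydroxygermacra-1(10)Z,4Z-dien-12,6-olide, via allyltin trichloride 23 (not isolated)
Conditions: SnCl4 (1.2 equiv), CH2Cl2, −78 °C, 22 added slowly to a final 0.002 M; −78 → −40 °C; aqueous NaHCO3
Reagents that add atoms: none
Why: SnCl4 binds the C9 hydroxyl and transmetallates the stannane in an SE2′ sense on the hydroxyl face of the Z alkene (C9–H eclipsing C1 to avoid A(1,3) strain), giving tertiary allyltin trichloride 23 with tin on C10; tin then binds the aldehyde and the allyl group is passed on through a six-membered chair (Sn, C10, C1, C2, C3, O) that forms C2–C3 and shifts the alkene to C1=C10. The closest known reactions are the tin tetrahalide-promoted additions of 4-hydroxy- and 4-alkoxy-alk-2-enylstannanes to aldehydes, which give (Z)-homoallylic alcohols with 1,5-induction, and Lewis acid-mediated intramolecular allylstannane–aldehyde macrocyclisations; the step uses the former within one molecule. The ten-membered carbocycle closes in a 10-exo-trig mode at the aldehyde carbon, the chair being fused to the forming ring along C10–C1–C2–C3. C3 (S) is controlled by the tin-bearing C10 centre (itself set from C9 by the hydroxyl-directed tin delivery) through the chair with C9 axial and C4 equatorial, which is the sense of the intermolecular 1,5-induction. The Z geometry of C1=C10 follows from the axial C9 substituent and from the lower strain of a cis alkene in the ten-membered ring, so the alkene geometry of the stannane itself is not carried over. The step needs C2 (α) rather than C10 (γ) bond formation, 1,2-addition to the enal and ring closure rather than oligomerisation; the relocation of tin to C10, the closed transition state and high dilution at −78 °C should secure these.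

Step 15
Reactants: 24 macrocyclic diol
Product: 25 (3S,6S,7S,9R,11R)-3,9-diacetoxygermacra-1(10)Z,4Z-dien-12,6-olide (target)
Conditions: Ac2O, pyridine, DMAP (cat.), CH2Cl2, 0 °C → rt
Reagents that add atoms: acetic anhydride, CC(=O)OC(C)=O
Why: DMAP-catalysed acylation should esterify both secondary allylic alcohols with retention, under conditions too weakly basic to epimerise C11.

**Compound list**

1 | prop-2-yn-1-ol | C#CCO | starting material
2 | bromomagnesium (Z)-3-(bromomagnesio)-2-methylprop-2-en-1-olate | Br[Mg]/C=C(/C)CO[Mg]Br | intermediate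
3 | (Z)-3-iodo-2-methylprop-2-en-1-ol | OC/C(C)=C\I | intermediate
4 | tert-butyl{[(Z)-3-iodo-2-methylprop-2-en-1-yl]oxy}dimethylsilane | CC(C)(C)[Si](C)(C)OC/C(C)=C\I | intermediate
5 | N-methoxy-N-methylbut-2-ynamide | CC#CC(=O)N(C)OC | starting material
6 | (Z)-{3-[(tert-butyldimethylsilyl)oxy]-2-methylprop-1-en-1-yl}lithium | CC(C)(C)[Si](C)(C)OC/C(C)=C\[Li] | intermediate
7 | (Z)-7-[(tert-butyldimethylsilyl)oxy]-6-methylhept-5-en-2-yn-4-one | CC(C)(C)[Si](C)(C)OC/C(C)=C\C(=O)C#CC | intermediate
8 | (R,Z)-7-[(tert-butyldimethylsilyl)oxy]-6-methylhept-5-en-2-yn-4-ol | CC(C)(C)[Si](C)(C)OC/C(C)=C\[C@@H](O)C#CC | intermediate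
9 | sodium (5R)-5-[(Z)-3-[(tert-butyldimethylsilyl)oxy]-2-methylprop-1-en-1-yl]-2,2-bis(2-methoxyethoxy)-3-methyl-2,5-dihydro-1,2-oxaaluminol-2-uide | CC(C)(C)[Si](C)(C)OC/C(C)=C\[C@H]1O[Al-](OCCOC)(OCCOC)C(C)=C1.[Na+] | intermediate
10 | (2Z,4R,5Z)-7-[(tert-butyldimethylsilyl)oxy]-2-iodo-6-methylhepta-2,5-dien-4-ol | CC(C)(C)[Si](C)(C)OC/C(C)=C\[C@@H](O)/C=C(\I)C | intermediate
11 | (R)-5-[(Z)-3-[(tert-butyldimethylsilyl)oxy]-2-methylprop-1-en-1-yl]-3-methylfuran-2(5H)-one | CC(C)(C)[Si](C)(C)OC/C(C)=C\[C@@H]1C=C(C)C(=O)O1 | intermediate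
12 | (1,3-dioxolan-2-ylmethyl)magnesium bromide | Br[Mg]CC1OCCO1 | starting material
13 | trimethylsilyl ketene acetal of 14, (4S,5R)-configured 2-(trimethylsilyloxy)-3-methyl-4,5-dihydrofuran | CC(C)(C)[Si](C)(C)OC/C(C)=C\[C@@H]1[C@@H](CC2OCCO2)C(C)=C(O[Si](C)(C)C)O1 | intermediate
14 | (3R,4S,5S)-4-(1,3-dioxolan-2-ylmethyl)-5-[(Z)-3-[(tert-butyldimethylsilyl)oxy]-2-methylprop-1-en-1-yl]-3-methyldihydrofuran-2(3H)-one | CC(C)(C)[Si](C)(C)OC/C(C)=C\[C@@H]1[C@@H](CC2OCCO2)[C@@H](C)C(=O)O1 | intermediate
15 | 2-[(2S,3S,4R)-2-[(Z)-3-hydroxy-2-methylprop-1-en-1-yl]-4-methyl-5-oxooxolan-3-yl]acetaldehyde | OC/C(C)=C\[C@@H]1[C@@H](CC=O)[C@@H](C)C(=O)O1 | intermediate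
16 | but-2-yn-1-ol | CC#CCO | starting material
17 | sodium 2,2-bis(2-methoxyethoxy)-3-methyl-2,5-dihydro-1,2-oxaaluminol-2-uide | [Na+].COCCO[Al-]1(OCCOC)OCC=C1C | intermediate
18 | (Z)-3-iodobut-2-en-1-ol | OC/C=C(/C)I | intermediate
19 | (Z)-1-chloro-3-iodobut-2-ene | ClC/C=C(/C)I | intermediate
20 | (Z)-tributyl(3-iodobut-2-en-1-yl)stannane | CCCC[Sn](CCCC)(CCCC)C/C=C(/C)I | intermediate
21 | (3R,4S,5S)-4-[(2R,3Z)-2-hydroxy-3-methyl-5-(tributylstannyl)pent-3-en-1-yl]-5-[(Z)-3-hydroxy-2-methylprop-1-en-1-yl]-3-methyldihydrofuran-2(3H)-one | OC/C(C)=C\[C@@H]1[C@@H](C[C@H](/C(=C\C[Sn](CCCC)(CCCC)CCCC)C)O)[C@@H](C)C(=O)O1 | intermediate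
22 | (Z)-3-[(2S,3S,4R)-3-[(2R,3Z)-2-hydroxy-3-methyl-5-(tributylstannyl)pent-3-en-1-yl]-4-methyl-5-oxooxolan-2-yl]-2-methylprop-2-enal | O=C/C(C)=C\[C@@H]1[C@@H](C[C@H](/C(=C\C[Sn](CCCC)(CCCC)CCCC)C)O)[C@@H](C)C(=O)O1 | intermediate
23 | (Z)-3-[(2S,3S,4R)-3-[(2R,3R)-2-hydroxy-3-methyl-3-(trichlorostannyl)pent-4-en-1-yl]-4-methyl-5-oxooxolan-2-yl]-2-methylprop-2-enal | O=C/C(C)=C\[C@@H]1[C@@H](C[C@@H](O)[C@@](C)(C=C)[Sn](Cl)(Cl)Cl)[C@@H](C)C(=O)O1 | intermediate
24 | (3S,6S,7S,9R,11R)-3,9-dihydroxygermacra-1(10)Z,4Z-dien-12,6-olide | O[C@H]1C/C=C(/C)[C@H](O)C[C@@H]2[C@@H](/C=C\1C)OC(=O)[C@@H]2C | intermediate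
25 | (3S,6S,7S,9R,11R)-3,9-diacetoxygermacra-1(10)Z,4Z-dien-12,6-olide, i.e. (3R,3aS,5R,6Z,9S,10Z,11aS)-3,6,10-trimethyl-2-oxo-2,3,3a,4,5,8,9,11a-octahydrocyclodeca[b]furan-5,9-diyl diacetate | CC(=O)O[C@H]1C/C=C(/C)[C@H](OC(C)=O)C[C@@H]2[C@@H](/C=C\1C)OC(=O)[C@@H]2C | target

**Step count.** Total: 15 steps. Longest linear sequence: 12 steps (steps 1–8 and 12–15, from prop-2-yn-1-ol).

**Steps most likely to fail**

Step 14. The strain of the bicyclic transition state may override the control from the tin-bearing C10 centre, so that the aldehyde is attacked on the other face and the C3 epimer forms, alone or in a mixture. The fallback sets the C3 centre by reagent control after ring closure instead of during it. It sets out from 22: acetylation of the C9 hydroxyl (Ac2O, pyridine) would give (2R,3Z)-configured 9-acetoxy stannyl enal F1. The same SnCl4 ring closure would give the 9-acetoxy macrocyclic C3 alcohol, drawn as its 3R epimer, F2, whatever the configuration at C3. MnO2 in CH2Cl2 would oxidise the allylic alcohol to the ten-membered 3-oxo-9-acetate F3. (R)-Me-CBS oxazaborolidine with catecholborane (alkenyl as the large group, C2 methylene as the small one) should then give the 3S alcohol 9-acetate F4. Acetylation of F4 under the conditions of step 15 comes back to the route at 25.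

Step 7. The Grignard reagent may deprotonate the doubly activated C6–H of the butenolide (loss of optical purity, furan formation), and the protonation at C11 may lose its facial preference. The fallback replaces the polar addition and protonation by a radical addition and hydrogen-atom transfer under neutral conditions. It sets out from 11: a Giese addition with 2-(bromomethyl)-1,3-dioxolane, Bu3SnH (slow addition) and AIBN in benzene at 80 °C should add the nucleophilic dioxolanylmethyl radical to C7 anti to the C6 substituent. Hydrogen-atom transfer to the C11 radical anti to the new substituent then gives 14 directly (no new compound, F0), where the fallback rejoins the route.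

Step 11. The stannyl anion may attack the alkenyl iodide (halogen–metal exchange or substitution) instead of displacing the allylic chloride, and the iodoalkene geometry may scramble. The fallback introduces tin after the fragment union by π-allylpalladium chemistry. It sets out from 18: acetylation (Ac2O, pyridine) would give (Z)-3-iodobut-2-en-1-yl acetate F5. Nozaki–Hiyama–Kishi coupling of F5 with 15 under the conditions of step 12 would give the (2R,3Z)-5-acetoxy-2-hydroxy-3-methylpent-3-enyl lactone F6. Stannylation of the primary allylic acetate with Bu3Sn–SnBu3, catalysed by zerovalent palladium (Pd2(dba)3, LiCl, DMF, rt), should place tin on the less hindered terminus and come back to the route at 21.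

**Further compounds**

F1 | step 14 | (2R,3Z)-1-[(2S,3S,4R)-2-[(Z)-2-methyl-3-oxoprop-1-en-1-yl]-4-methyl-5-oxooxolan-3-yl]-3-methyl-5-(tributylstannyl)pent-3-en-2-yl acetate | O=C/C(C)=C\[C@@H]1[C@@H](C[C@H](/C(=C\C[Sn](CCCC)(CCCC)CCCC)C)OC(C)=O)[C@@H](C)C(=O)O1
F2 | step 14 | (3R,6S,7S,9R,11R)-9-acetoxy-3-hydroxygermacra-1(10)Z,4Z-dien-12,6-olide | O[C@@H]1C/C=C(/C)[C@H](OC(C)=O)C[C@@H]2[C@@H](/C=C\1C)OC(=O)[C@@H]2C
F3 | step 14 | (6S,7S,9R,11R)-9-acetoxy-3-oxogermacra-1(10)Z,4Z-dien-12,6-olide | O=C1C/C=C(/C)[C@H](OC(C)=O)C[C@@H]2[C@@H](/C=C\1C)OC(=O)[C@@H]2C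
F4 | step 14 | (3S,6S,7S,9R,11R)-9-acetoxy-3-hydroxygermacra-1(10)Z,4Z-dien-12,6-olide | O[C@H]1C/C=C(/C)[C@H](OC(C)=O)C[C@@H]2[C@@H](/C=C\1C)OC(=O)[C@@H]2C
F0 | step 7 | none | none
F5 | step 11 | (Z)-3-iodobut-2-en-1-yl acetate | CC(=O)OC/C=C(/C)I
F6 | step 11 | (2Z,4R)-4-hydroxy-5-[(2S,3S,4R)-2-[(Z)-3-hydroxy-2-methylprop-1-en-1-yl]-4-methyl-5-oxooxolan-3-yl]-3-methylpent-2-en-1-yl acetate | OC/C(C)=C\[C@@H]1[C@@H](C[C@H](/C(=C\COC(C)=O)C)O)[C@@H](C)C(=O)O1
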